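## Retrosynthetic overview

1. The enyne C(sp)–C(sp2) bond is cut last: Sonogashira coupling of methyl 4-[(2R,5S)-5-ethynyloxolan-2-yl]butanoate with (1Z,9E)-1-bromo-10-iododeca-1,9-diene. The diene comes from cyclooctene by end-differentiating ozonolysis, Z-bromomethylenation and E-iodo-olefination.
2. The ethynyl ester goes back to (2R,5S)-2-allyl-5-(silyloxymethyl)oxolan-3-one: the ring ketone is deleted (reduction, Barton–McCombie), the allyl group is grown to the butanoate (cross-metathesis with methyl acrylate, hydrogenation), and CH2OSi becomes C≡CH (desilylation, oxidation, Ohira–Bestmann).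
3. The strategy rests on the 2,5-trans oxolane (O1, C2 carrying the enyne, C5 carrying the butanoate chain): the C5 substituent is an allyl group handed over from the ring oxygen O1. The oxolane, the only ring, closes in that step: diazoketone → copper carbenoid → cyclic oxonium ylide (O1–C5 bond) → [2,3]-shift (C5–CH2 bond), trans to the C2 substituent.
4. The diazoketone, (S)-4-(allyloxy)-5-(silyloxy)-1-diazopentan-2-one, is made in five steps from dimethyl (S)-malate, whose carbinol carbon becomes C2 of the target.

Key step: step 6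

Assumption: the carbinol centre formed at ring C3 on ketone reduction is removed two steps later, so the alcohol and its thiocarbonyl derivative are carried as C3-epimer mixtures and their SMILES leave C3 open.

## Route

Step 1
Reactants: 1 dimethyl (S)-malate
Product: 2 methyl (S)-3,4-dihydroxybutanoate
Conditions: BH3·SMe2, NaBH4 (5 mol %), THF, 0 °C → rt; then MeOH
Reagents that add atoms: none
Why: Hydroxyl-directed borane reduction: the alkoxyborane formed at the free OH delivers hydride through a five-membered chelate to the neighbouring ester only, so the α-hydroxy ester is reduced, the remote ester survives and the stereocentre is untouched.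

Step 2
Reactants: 2 methyl (S)-3,4-dihydroxybutanoate
Product: 3 methyl (S)-4-[(tert-butyldiphenylsilyl)oxy]-3-hydroxybutanoate
Conditions: TBDPSCl, imidazole, CH2Cl2, 0 °C
Reagents that add atoms: tert-butyl(chloro)diphenylsilane (TBDPSCl), CC(C)(C)[Si](Cl)(c1ccccc1)c1ccccc1
Why: Selective silyl protection: the bulky silyl chloride reacts much faster with the primary than with the secondary hydroxyl.

Step 3
Reactants: 3 methyl (S)-4-[(tert-butyldiphenylsilyl)oxy]-3-hydroxybutanoate; 4 allyl 2,2,2-trichloroacetimidate
Product: 5 methyl (S)-3-(allyloxy)-4-[(tert-butyldiphenylsilyl)oxy]butanoate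
Conditions: TfOH (10 mol %), cyclohexane/CH2Cl2 2:1, 0 °C → rt
Reagents that add atoms: none
Why: Acid-catalysed O-alkylation with a trichloroacetimidate avoids the retro-aldol and β-elimination that a β-hydroxy ester suffers under NaH/allyl halide conditions; the TBDPS ether tolerates catalytic TfOH and the C–O bond at the stereocentre is not broken.

Step 4
Reactants: 5 methyl (S)-3-(allyloxy)-4-[(tert-butyldiphenylsilyl)oxy]butanoate
Product: 6 (S)-3-(allyloxy)-4-[(tert-butyldiphenylsilyl)oxy]butanoic acid
Conditions: LiOH·H2O, THF/MeOH/H2O, 0 °C → rt; then 1 M HCl to pH 3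
Reagents that add atoms: lithium hydroxide, [Li+].[OH-]
Why: Ester saponification; the allyl ether and the TBDPS ether are stable to cold aqueous LiOH and to brief mild acidification.

Step 5
Reactants: 6 (S)-3-(allyloxy)-4-[(tert-butyldiphenylsilyl)oxy]butanoic acid
Product: 8 (S)-4-(allyloxy)-5-[(tert-butyldiphenylsilyl)oxy]-1-diazopentan-2-one, via isobutyl carbonic mixed anhydride 7 (not isolated)
Conditions: i-BuOCOCl, Et3N, Et2O, −20 °C; then CH2N2 (excess) in Et2O, 0 °C → rt
Reagents that add atoms: diazomethane, C=[N+]=[N-]; isobutyl chloroformate, CC(C)COC(Cl)=O (its atoms stay only in 7)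
Why: C-acylation of diazomethane by a mixed carbonic anhydride (first stage of an Arndt–Eistert sequence) gives the α-diazoketone without exposing the silyl and allyl ethers to the HCl an acid chloride would release.

Step 6
Reactants: 8 (S)-4-(allyloxy)-5-[(tert-butyldiphenylsilyl)oxy]-1-diazopentan-2-one
Product: 10 (2R,5S)-2-allyl-5-{[(tert-butyldiphenylsilyl)oxy]methyl}oxolan-3-one, via cyclic allyloxonium ylide 9 (not isolated)
Conditions: Cu(acac)2 (5 mol %), THF, reflux, slow addition of 8
Reagents that add atoms: none
Why: Dinitrogen is expelled at copper and the electron-poor copper carbenoid is trapped by a lone pair of the allyl ether oxygen; this O–C bond (O1–C5 in target numbering, O1–C2 of 10) closes the oxolane as ylide 9, a five-membered closure onto the carbenoid carbon that is exo with respect to the Cu=C bond. In 9 the carbanionic carbon and the far end of the O-allyl group are joined in a concerted suprafacial [2,3]-sigmatropic shift through an envelope-shaped five-centre transition state while the O–CH2 bond is cleaved, which makes the C–CH2 bond to the future butanoate chain. This is the known copper-catalysed tandem oxonium ylide formation and [2,3]-rearrangement of allyl ethers tethered to diazoketones, which gives 2,5-disubstituted oxolan-3-ones. The one new stereocentre (C2 of 10, R) is set by the malate-derived centre next to the ylide oxygen: its CH2OSi group prefers a pseudo-equatorial position, the allyl group on oxygen lies anti to it, and because the shift is suprafacial the allyl group arrives at carbon on that same face, trans to CH2OSi. The step needs 2,5-trans diastereoselectivity, secured by that adjacent centre, and chemoselectivity for ylide formation over C–H insertion, cyclopropanation and [1,2]-shift, secured by the acetylacetonate-ligated copper carbenoid, the favourable five-membered ylide ring and the absence of any other accessible Lewis-basic site (the hindered silyl ether does not compete).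

Step 7
Reactants: 10 (2R,5S)-2-allyl-5-{[(tert-butyldiphenylsilyl)oxy]methyl}oxolan-3-one
Product: 11 (2R,5S)-2-allyl-5-{[(tert-butyldiphenylsilyl)oxy]methyl}oxolan-3-ol (C3 epimers)
Conditions: NaBH4, MeOH, −20 °C
Reagents that add atoms: none
Why: Fast borohydride reduction at low temperature removes the ketone before the α-centre C2 can epimerise or O1 can be β-eliminated; the configuration of the new carbinol is irrelevant.

Step 8
Reactants: 11 (2R,5S)-2-allyl-5-{[(tert-butyldiphenylsilyl)oxy]methyl}oxolan-3-ol (C3 epimers)
Product: 12 O-[(2R,5S)-2-allyl-5-{[(tert-butyldiphenylsilyl)oxy]methyl}oxolan-3-yl] 1H-imidazole-1-carbothioate (C3 epimers)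
Conditions: 1,1'-thiocarbonyldiimidazole, DMAP (cat.), 1,2-dichloroethane, 60 °C
Reagents that add atoms: 1,1'-thiocarbonyldiimidazole, S=C(n1ccnc1)n1ccnc1
Why: Thioacylation of the secondary alcohol under non-basic conditions gives the thiocarbonyl derivative needed for radical deoxygenation.

Step 9
Reactants: 12 O-[(2R,5S)-2-allyl-5-{[(tert-butyldiphenylsilyl)oxy]methyl}oxolan-3-yl] 1H-imidazole-1-carbothioate (C3 epimers)
Product: 13 (2S,5S)-2-allyl-5-{[(tert-butyldiphenylsilyl)oxy]methyl}oxolane
Conditions: Bu3SnH, AIBN (cat.), toluene, 100 °C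
Reagents that add atoms: none
Why: Barton–McCombie deoxygenation: the stannyl radical adds to C=S, the C3–O bond fragments and the secondary C3 radical takes H from Bu3SnH; C2 and C5 are not involved (the descriptor at C2 changes only through CIP priorities) and the pent-4-enyl-type radical has no favourable cyclisation mode onto the allyl group.

Step 10
Reactants: 13 (2S,5S)-2-allyl-5-{[(tert-butyldiphenylsilyl)oxy]methyl}oxolane; 14 methyl acrylate
Product: 15 methyl (E)-4-[(2S,5S)-5-{[(tert-butyldiphenylsilyl)oxy]methyl}oxolan-2-yl]but-2-enoate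
Conditions: 14 (5 equiv), second-generation Grubbs catalyst (H2IMes)(PCy3)Cl2Ru=CHPh (3 mol %), CH2Cl2, 40 °C
Reagents that add atoms: none
Why: Olefin cross-metathesis of a terminal alkene with excess electron-poor acrylate gives the E-enoate selectively; the ether and silyl ether are inert to the ruthenium carbene.

Step 11
Reactants: 15 methyl (E)-4-[(2S,5S)-5-{[(tert-butyldiphenylsilyl)oxy]methyl}oxolan-2-yl]but-2-enoate
Product: 16 methyl 4-[(2R,5S)-5-{[(tert-butyldiphenylsilyl)oxy]methyl}oxolan-2-yl]butanoate
Conditions: H2 (1 atm), 10% Pd/C, EtOAc, rt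
Reagents that add atoms: none
Why: Heterogeneous hydrogenation of the conjugated C=C; the ester, oxolane and silyl ether are untouched (the C2 descriptor changes only through CIP priorities).

Step 12
Reactants: 16 methyl 4-[(2R,5S)-5-{[(tert-butyldiphenylsilyl)oxy]methyl}oxolan-2-yl]butanoate
Product: 17 methyl 4-[(2R,5S)-5-(hydroxymethyl)oxolan-2-yl]butanoate
Conditions: TBAF, AcOH, THF, 0 °C → rt
Reagents that add atoms: none
Why: Fluoride-induced cleavage of the Si–O bond; acetic acid buffers the medium so that the methyl ester is not hydrolysed.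

Step 13
Reactants: 17 methyl 4-[(2R,5S)-5-(hydroxymethyl)oxolan-2-yl]butanoate
Product: 18 methyl 4-[(2R,5S)-5-formyloxolan-2-yl]butanoate
Conditions: Dess–Martin periodinane, CH2Cl2, 0 °C → rt
Reagents that add atoms: none
Why: Dess–Martin oxidation converts the primary alcohol to the aldehyde under near-neutral conditions that leave the α-oxygenated stereocentre intact; the aldehyde is used at once.

Step 14
Reactants: 18 methyl 4-[(2R,5S)-5-formyloxolan-2-yl]butanoate
Product: 19 methyl 4-[(2R,5S)-5-ethynyloxolan-2-yl]butanoate
Conditions: dimethyl (1-diazo-2-oxopropyl)phosphonate, K2CO3, MeOH, 0 °C → rt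
Reagents that add atoms: dimethyl (1-diazo-2-oxopropyl)phosphonate, COP(=O)(OC)C(=[N+]=[N-])C(C)=O
Why: Ohira–Bestmann homologation: the diazomethylphosphonate anion formed in situ adds to the aldehyde, and loss of phosphate and N2 gives an alkylidene carbene whose 1,2-H shift gives the terminal alkyne; methanol makes transesterification of the methyl ester degenerate and the mild carbonate base at 0 °C should spare the α-alkoxy centre.

Step 15
Reactants: 20 cyclooctene
Product: 23 8,8-dimethoxyoctanal, via 8-hydroperoxy-8-methoxyoctanal 21 (not isolated), via 1-hydroperoxy-1,8,8-trimethoxyoctane 22 (not isolated)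
Conditions: O3, CH2Cl2/MeOH 5:1, −78 °C; TsOH·H2O (cat.), −78 °C → rt; NaHCO3; Me2S, rt
Reagents that add atoms: ozone, [O-][O+]=O; methanol, CO
Why: Ozonolysis in methanol gives an aldehyde at one terminus and an α-methoxy hydroperoxide at the other; acid acetalises only the free aldehyde and Me2S then reduces the hydroperoxide to the second aldehyde, so the two ends of the C8 chain emerge differentiated.

Step 16
Reactants: 23 8,8-dimethoxyoctanal
Product: 24 (Z)-1-bromo-9,9-dimethoxynon-1-ene
Conditions: [Ph3PCH2Br]Br, KOtBu, THF, −78 °C; then 23, −78 °C → rt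
Reagents that add atoms: (bromomethyl)triphenylphosphonium bromide, BrC[P+](c1ccccc1)(c1ccccc1)c1ccccc1.[Br-]
Why: Wittig reaction of the non-stabilised bromomethylene ylide under kinetic control at low temperature passes through the cis-oxaphosphetane and should give mainly the (Z)-bromoalkene; the acetal is inert to base.

Step 17
Reactants: 24 (Z)-1-bromo-9,9-dimethoxynon-1-ene
Product: 25 (Z)-9-bromonon-8-enal
Conditions: 1 M HCl, THF, rt
Reagents that add atoms: water, O
Why: Acid-catalysed acetal hydrolysis; the vinyl bromide is inert to dilute aqueous acid.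

Step 18
Reactants: 25 (Z)-9-bromonon-8-enal
Product: 26 (1Z,9E)-1-bromo-10-iododeca-1,9-diene
Conditions: CrCl2 (6 equiv), CHI3 (2 equiv), 1,4-dioxane/THF 6:1, 0 °C → rt, dark
Reagents that add atoms: iodoform, IC(I)I
Why: Takai olefination: the geminal dichromium species from CHI3 and CrCl2 adds to the aldehyde and anti elimination should give the (E)-iodoalkene; without a nickel co-catalyst divalent chromium does not insert into the vinyl bromide.

Step 19
Reactants: 19 methyl 4-[(2R,5S)-5-ethynyloxolan-2-yl]butanoate; 26 (1Z,9E)-1-bromo-10-iododeca-1,9-diene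
Product: 27 methyl 4-[(2R,5S)-5-[(3E,11Z)-12-bromododeca-3,11-dien-1-yn-1-yl]oxolan-2-yl]butanoate (CNP0170116.1)
Conditions: Pd(PPh3)4 (5 mol %), CuI (10 mol %), i-Pr2NH, THF, rt, degassed
Reagents that add atoms: none
Why: Sonogashira coupling: zerovalent palladium inserts into the C(sp2)–I bond much faster than into the C(sp2)–Br bond at room temperature, so the copper acetylide of 19 should couple only at the iodo terminus with retention of both alkene geometries; the ring stereocentres are not involved.

## Compound list

1 | dimethyl (S)-malate | COC(=O)C[C@H](O)C(=O)OC | starting material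
2 | methyl (S)-3,4-dihydroxybutanoate | COC(=O)C[C@H](O)CO | intermediate
3 | methyl (S)-4-[(tert-butyldiphenylsilyl)oxy]-3-hydroxybutanoate | COC(=O)C[C@H](O)CO[Si](c1ccccc1)(c1ccccc1)C(C)(C)C | intermediate
4 | allyl 2,2,2-trichloroacetimidate | C=CCOC(=N)C(Cl)(Cl)Cl | starting material
5 | methyl (S)-3-(allyloxy)-4-[(tert-butyldiphenylsilyl)oxy]butanoate | COC(=O)C[C@H](OCC=C)CO[Si](c1ccccc1)(c1ccccc1)C(C)(C)C | intermediate
6 | (S)-3-(allyloxy)-4-[(tert-butyldiphenylsilyl)oxy]butanoic acid | OC(=O)C[C@H](OCC=C)CO[Si](c1ccccc1)(c1ccccc1)C(C)(C)C | intermediate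
7 | (S)-3-(allyloxy)-4-[(tert-butyldiphenylsilyl)oxy]butanoic isobutyl carbonic anhydride (formed and consumed in step 5) | CC(C)COC(=O)OC(=O)C[C@H](OCC=C)CO[Si](c1ccccc1)(c1ccccc1)C(C)(C)C | intermediate
8 | (S)-4-(allyloxy)-5-[(tert-butyldiphenylsilyl)oxy]-1-diazopentan-2-one | [N-]=[N+]=CC(=O)C[C@H](OCC=C)CO[Si](c1ccccc1)(c1ccccc1)C(C)(C)C | intermediate
9 | (5S)-1-allyl-5-{[(tert-butyldiphenylsilyl)oxy]methyl}-3-oxooxolan-1-ium-2-ide, the cyclic oxonium ylide (formed and consumed in step 6) | C=CC[O+]1[CH-]C(=O)C[C@H]1CO[Si](c2ccccc2)(c3ccccc3)C(C)(C)C | intermediate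
10 | (2R,5S)-2-allyl-5-{[(tert-butyldiphenylsilyl)oxy]methyl}oxolan-3-one | C=CC[C@@H]1C(=O)C[C@@H](CO[Si](c2ccccc2)(c3ccccc3)C(C)(C)C)O1 | intermediate
11 | (2R,5S)-2-allyl-5-{[(tert-butyldiphenylsilyl)oxy]methyl}oxolan-3-ol, C3 epimers | C=CC[C@@H]1C(O)C[C@@H](CO[Si](c2ccccc2)(c3ccccc3)C(C)(C)C)O1 | intermediate
12 | O-[(2R,5S)-2-allyl-5-{[(tert-butyldiphenylsilyl)oxy]methyl}oxolan-3-yl] 1H-imidazole-1-carbothioate, C3 epimers | C=CC[C@@H]1C(OC(=S)n2ccnc2)C[C@@H](CO[Si](c3ccccc3)(c4ccccc4)C(C)(C)C)O1 | intermediate
13 | (2S,5S)-2-allyl-5-{[(tert-butyldiphenylsilyl)oxy]methyl}oxolane | C=CC[C@@H]1CC[C@@H](CO[Si](c2ccccc2)(c3ccccc3)C(C)(C)C)O1 | intermediate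
14 | methyl acrylate | C=CC(=O)OC | starting material
15 | methyl (E)-4-[(2S,5S)-5-{[(tert-butyldiphenylsilyl)oxy]methyl}oxolan-2-yl]but-2-enoate | COC(=O)/C=C/C[C@@H]1CC[C@@H](CO[Si](c2ccccc2)(c3ccccc3)C(C)(C)C)O1 | intermediate
16 | methyl 4-[(2R,5S)-5-{[(tert-butyldiphenylsilyl)oxy]methyl}oxolan-2-yl]butanoate | COC(=O)CCC[C@@H]1CC[C@@H](CO[Si](c2ccccc2)(c3ccccc3)C(C)(C)C)O1 | intermediate
17 | methyl 4-[(2R,5S)-5-(hydroxymethyl)oxolan-2-yl]butanoate | COC(=O)CCC[C@@H]1CC[C@@H](CO)O1 | intermediate
18 | methyl 4-[(2R,5S)-5-formyloxolan-2-yl]butanoate | COC(=O)CCC[C@@H]1CC[C@@H](C=O)O1 | intermediate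
19 | methyl 4-[(2R,5S)-5-ethynyloxolan-2-yl]butanoate | COC(=O)CCC[C@@H]1CC[C@@H](C#C)O1 | intermediate
20 | cyclooctene | C1=CCCCCCC1 | starting material
21 | 8-hydroperoxy-8-methoxyoctanal (formed and consumed in step 15) | COC(OO)CCCCCCC=O | intermediate
22 | 1-hydroperoxy-1,8,8-trimethoxyoctane (formed and consumed in step 15) | COC(OO)CCCCCCC(OC)OC | intermediate
23 | 8,8-dimethoxyoctanal | COC(OC)CCCCCCC=O | intermediate
24 | (Z)-1-bromo-9,9-dimethoxynon-1-ene | COC(OC)CCCCCC/C=C\Br | intermediate
25 | (Z)-9-bromonon-8-enal | O=CCCCCCC/C=C\Br | intermediate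
26 | (1Z,9E)-1-bromo-10-iododeca-1,9-diene | I/C=C/CCCCCC/C=C\Br | intermediate
27 | methyl 4-[(2R,5S)-5-[(3E,11Z)-12-bromododeca-3,11-dien-1-yn-1-yl]oxolan-2-yl]butanoate | COC(=O)CCC[C@@H]1CC[C@@H](C#C/C=C/CCCCCC/C=C\Br)O1 | target

## Step count and risks

Total step count: 19. Longest linear sequence: 15 steps (steps 1–14 and 19, from dimethyl (S)-malate); the side chain (steps 15–18) joins in step 19.

Steps most likely to fail:

Step 6. The carbenoid may be diverted into C–H insertion next to oxygen, cyclopropanation of the allyl group, a [1,2]-shift or carbene dimerisation, or the rearrangement may lose its trans selectivity. The fallback sets out from diazoketone 8, builds the ring by lactonisation and introduces the allyl group by oxocarbenium C-allylation, and comes back at 13, so that steps 7–9 fall away. Silver-catalysed Wolff rearrangement of 8 in methanol (PhCO2Ag, Et3N, MeOH, rt) would give the homologated ester methyl (S)-4-(allyloxy)-5-[(tert-butyldiphenylsilyl)oxy]pentanoate F1. Isomerisation of its allyl ether to the prop-1-enyl ether with H2-activated [Ir(cod)(PMePh2)2]PF6 in THF, then TsOH·H2O in wet CH2Cl2, would hydrolyse the enol ether and close the γ-lactone (S)-5-{[(tert-butyldiphenylsilyl)oxy]methyl}oxolan-2-one F2. Reduction with i-Bu2AlH at −78 °C and acetylation in the same flask (Ac2O, pyridine, DMAP) would give the lactol acetate (5S)-5-{[(tert-butyldiphenylsilyl)oxy]methyl}oxolan-2-yl acetate F3. Allyltrimethylsilane with BF3·OEt2 in CH2Cl2 at −78 °C should then attack the oxocarbenium ion mainly anti to the C5 substituent and give 13; this is expected to be less selective than the ylide route, so the cis isomer would be removed by chromatography.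

Step 16. Z-selectivity in the Wittig bromomethylenation may be incomplete, and the E-bromoalkene would be hard to separate and would be carried to the end. The fallback sets out from 23 and comes back at 24. Ramirez dibromo-olefination (CBr4, PPh3, Et3N to protect the acetal, CH2Cl2, 0 °C) would give 1,1-dibromo-9,9-dimethoxynon-1-ene F4. Palladium-catalysed hydrogenolysis with Bu3SnH (Pd(PPh3)4 cat., toluene, rt) should then remove only the bromine trans to the alkyl chain, because zerovalent palladium inserts into the less hindered C–Br bond, leaving the (Z)-bromoalkene 24.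

Step 18. E-selectivity in the chromium-mediated iodo-olefination of an unbranched aldehyde may be incomplete, which would put a (3Z) isomer into the final enyne. The fallback sets out from 25 and comes back at 26. Ohira–Bestmann homologation of 25 (dimethyl (1-diazo-2-oxopropyl)phosphonate, K2CO3, MeOH) would give (Z)-1-bromodec-1-en-9-yne F5. Syn-hydrozirconation of the terminal alkyne with Cp2Zr(H)Cl (1.1 equiv, THF, rt), which is much faster than reaction at the disubstituted bromoalkene, followed by iodinolysis with I2 at 0 °C with retention, would give the (E)-iodoalkene 26.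

## Further compounds

F1 | step 6 | methyl (S)-4-(allyloxy)-5-[(tert-butyldiphenylsilyl)oxy]pentanoate | COC(=O)CC[C@H](OCC=C)CO[Si](c1ccccc1)(c1ccccc1)C(C)(C)C
F2 | step 6 | (S)-5-{[(tert-butyldiphenylsilyl)oxy]methyl}oxolan-2-one | O=C1CC[C@@H](CO[Si](c2ccccc2)(c3ccccc3)C(C)(C)C)O1
F3 | step 6 | (5S)-5-{[(tert-butyldiphenylsilyl)oxy]methyl}oxolan-2-yl acetate, anomer mixture | CC(=O)OC1CC[C@@H](CO[Si](c2ccccc2)(c3ccccc3)C(C)(C)C)O1
F4 | step 16 | 1,1-dibromo-9,9-dimethoxynon-1-ene | COC(OC)CCCCCCC=C(Br)Br
F5 | step 18 | (Z)-1-bromodec-1-en-9-yne | C#CCCCCCC/C=C\Br
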